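Ring C is a cyclic acyloin: the C4 ketone and the C3 carbinol share the C3–C4 bond, and C2 carries the ring B aryl group and O1, so C2–H is acidic while C3 is a formyl carbon. The route cuts C3–C4. Under a chiral triazolylidene the ring A formyl group of a dialdehyde becomes the nucleophile and attacks the second formyl group, closing ring C and setting C2 and C3 at once while the racemic, enolisable precursor funnels to one enantiomer. The precursor is a benzaldehyde with MOM (methoxymethyl) on O7, prenyl on O5 and a 1-aryl-2-oxoethyl arm on O1; a Claisen shift from O5 to C6 builds the 1,1-dimethylallyl group.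

Key step: step 7

Assumption: racemic methyl 4-hydroxymandelate (5) is bought as such; if only 4-hydroxymandelic acid is at hand, one acid-catalysed esterification in methanol precedes step 3.
Assumption: the sense of asymmetric induction of the aminoindanol-derived triazolium salt on dialdehyde 10 cannot be assigned in advance; both enantiomers of the salt are equally available, and the route is written for the one that proves to lead to the (2R,3R) series.

Step 1
Reactants: 1 2,4,6-trihydroxybenzaldehyde
Product: 2 2,6-dihydroxy-4-(methoxymethoxy)benzaldehyde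
Conditions: MOMCl (1.0 equiv), i-Pr2NEt (1.1 equiv), THF, −20 to 0 °C
Reagents that add atoms: chloromethyl methyl ether (MOMCl), COCCl
Why: Williamson-type O-alkylation in which the 4-hydroxyl, para to the formyl group, unhindered and not held in the hydrogen bond to the carbonyl oxygen, should react first with one equivalent of MOMCl, the symmetrical mono-ether being separable from the 2-O isomer and the bis-ether.

Step 2
Reactants: 2 2,6-dihydroxy-4-(methoxymethoxy)benzaldehyde; 3 1-bromo-3-methylbut-2-ene (prenyl bromide)
Product: 4 2-hydroxy-4-(methoxymethoxy)-6-[(3-methylbut-2-en-1-yl)oxy]benzaldehyde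
Conditions: K2CO3 (1.1 equiv), acetone, rt
Reagents that add atoms: none
Why: Williamson ether synthesis on two equivalent phenols, which should stop after one O-prenylation because the remaining hydroxyl is then locked in a hydrogen bond to the formyl oxygen and is far less nucleophilic.

Step 3
Reactants: 5 methyl 2-hydroxy-2-(4-hydroxyphenyl)acetate (methyl 4-hydroxymandelate, racemic)
Product: 6 methyl 2-hydroxy-2-[4-(methoxymethoxy)phenyl]acetate (racemic)
Conditions: MOMCl (1.1 equiv), K2CO3, acetone, 0 °C to rt
Reagents that add atoms: chloromethyl methyl ether (MOMCl), COCCl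
Why: Chemoselective Williamson-type MOM protection, since carbonate deprotonates only the phenol and leaves the secondary benzylic alcohol free for the coupling; no stereocentre is created.

Step 4
Reactants: 4 2-hydroxy-4-(methoxymethoxy)-6-[(3-methylbut-2-en-1-yl)oxy]benzaldehyde; 6 methyl 2-hydroxy-2-[4-(methoxymethoxy)phenyl]acetate (racemic)
Product: 7 methyl 2-{2-formyl-5-(methoxymethoxy)-3-[(3-methylbut-2-en-1-yl)oxy]phenoxy}-2-[4-(methoxymethoxy)phenyl]acetate (racemic)
Conditions: PPh3, diisopropyl azodicarboxylate (DIAD), THF, 0 °C to rt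
Reagents that add atoms: none
Why: Mitsunobu etherification in which the acidic, chelated salicylaldehyde-type phenol displaces the activated mandelate carbinol by SN2 (this carbinol has no beta-hydrogen and cannot eliminate), so the O1–C2 bond forms under neutral conditions; the future C2 is made as a racemate on purpose.

Step 5
Reactants: 7 methyl 2-{2-formyl-5-(methoxymethoxy)-3-[(3-methylbut-2-en-1-yl)oxy]phenoxy}-2-[4-(methoxymethoxy)phenyl]acetate (racemic)
Product: 8 2-{2-(hydroxymethyl)-5-(methoxymethoxy)-3-[(3-methylbut-2-en-1-yl)oxy]phenoxy}-2-[4-(methoxymethoxy)phenyl]ethan-1-ol (racemic)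
Conditions: LiAlH4, THF, 0 °C; aqueous potassium sodium tartrate (KNaC4H4O6) work-up
Reagents that add atoms: none
Why: Hydride reduction of the aldehyde and the ester to the two primary alcohols, to which aryl ethers, MOM acetals and the prenyl alkene are inert; the neutral work-up protects the acid-sensitive trioxygenated benzylic alcohol.

Step 6
Reactants: 8 2-{2-(hydroxymethyl)-5-(methoxymethoxy)-3-[(3-methylbut-2-en-1-yl)oxy]phenoxy}-2-[4-(methoxymethoxy)phenyl]ethan-1-ol (racemic)
Product: 10 2-{2-formyl-5-(methoxymethoxy)-3-[(3-methylbut-2-en-1-yl)oxy]phenoxy}-2-[4-(methoxymethoxy)phenyl]acetaldehyde (racemic), via hydroxy aldehyde 9 (not isolated)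
Conditions: Dess–Martin periodinane (2.5 equiv), NaHCO3, CH2Cl2, 0 °C to rt; crude product used at once
Reagents that add atoms: none
Why: Dess–Martin oxidation of both primary alcohols under bicarbonate buffering, a non-basic and non-ionising method that should spare the MOM and prenyl ethers and stop at the aldehyde stage, the benzylic alcohol reacting first (9) and the labile alpha-aryl-alpha-aryloxy aldehyde being carried on without chromatography.

Step 7
Reactants: 10 2-{2-formyl-5-(methoxymethoxy)-3-[(3-methylbut-2-en-1-yl)oxy]phenoxy}-2-[4-(methoxymethoxy)phenyl]acetaldehyde (racemic)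
Product: 11 (2R,3R)-3-hydroxy-7-(methoxymethoxy)-2-[4-(methoxymethoxy)phenyl]-5-[(3-methylbut-2-en-1-yl)oxy]chroman-4-one
Conditions: cis-2-(pentafluorophenyl)-5a,10b-dihydro-4H,6H-indeno[2,1-b][1,2,4]triazolo[4,3-d][1,4]oxazin-2-ium tetrafluoroborate (15 mol%, the enantiomer that leads to the 2R,3R series), i-Pr2NEt (1.0 equiv), toluene (0.02 M), 4 Å molecular sieves, argon, 0 °C to rt
Reagents that add atoms: none
Why: Proposed new method: the triazolylidene set free by i-Pr2NEt adds to the ring A formyl group of 10, proton transfer gives the hydroxy-enamine (Breslow-type) acyl anion equivalent at the future C4, this carbon attacks the tethered formyl carbon (future C3) and collapse of the adduct releases the carbene and the C4 ketone, the closest known reaction type being the chiral triazolium-catalysed intramolecular crossed benzoin of 2-formylaryl ethers onto tethered ketones (3-hydroxychroman-4-ones), which has not been shown with an enolisable aldehyde acceptor or with dynamic kinetic resolution. Ring C closes in the 6-exo-trig mode (C4 attacks C3 and the carbonyl oxygen stays outside the ring). C2 is set by catalyst control, because its hydrogen sits between aryl, aryloxy and formyl groups, so the amine should interconvert the enantiomers of 10 through the enol faster than either cyclises while the chiral acyl anion equivalent consumes the (R)-aldehyde preferentially. C3 is set in the same bond formation by attack on the aldehyde face that places the new hydroxyl trans to the pseudo-equatorial C2 aryl group in a half-chair transition state, and this trans ketol is also the more stable epimer, so any enolisation at C3 converges on it. The step needs donor/acceptor chemoselectivity and the C4-ketone regiochemistry, and the substrate secures both in that carbene adducts of the aliphatic aldehyde, the isomeric 4-hydroxychroman-3-one and the five-ring aldol adduct of the enol with the ring A aldehyde can all revert (retro-benzoin, enediol tautomerism, retro-aldol), whereas the C4 ketone conjugated with the trioxygenated ring A is a poor electrophile for the carbene and acts as the sink. The one irreversible leak, loss of the O1 aryloxide from an acyl anion equivalent formed at the aliphatic aldehyde, is held back by the alpha-branching of that aldehyde, the weak amine base, the apolar solvent and the electron-poor N-pentafluorophenyl catalyst.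

Step 8
Reactants: 11 (2R,3R)-3-hydroxy-7-(methoxymethoxy)-2-[4-(methoxymethoxy)phenyl]-5-[(3-methylbut-2-en-1-yl)oxy]chroman-4-one
Product: 13 (2R,3R)-3,5-dihydroxy-7-(methoxymethoxy)-2-[4-(methoxymethoxy)phenyl]-6-(2-methylbut-3-en-2-yl)chroman-4-one, via ortho-dienone 12 (not isolated)
Conditions: Eu(fod)3 [tris(6,6,7,7,8,8,8-heptafluoro-2,2-dimethyloctane-3,5-dionato)europium] (0.2 equiv), NaHCO3, CHCl3, 45 °C
Reagents that add atoms: none
Why: Lewis-acid-catalysed aromatic Claisen rearrangement, a reaction type established for 5-O-prenyl flavanones, in which the europium chelate of the C4 carbonyl and O5 lets the prenyl group shift from O5 to C6 (the only free ortho position) with allylic inversion to dienone 12, and the mild temperature and acid-free medium are chosen so that 12 aromatises by loss of the C6 hydrogen before a second shift to C8 can occur; C2 and C3 are not involved.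

Step 9
Reactants: 13 (2R,3R)-3,5-dihydroxy-7-(methoxymethoxy)-2-[4-(methoxymethoxy)phenyl]-6-(2-methylbut-3-en-2-yl)chroman-4-one
Product: 14 (2R,3R)-3,5,7-trihydroxy-2-(4-hydroxyphenyl)-6-(2-methylbut-3-en-2-yl)chroman-4-one (CNP0527000.1)
Conditions: 2 M HCl, MeOH–THF, 40 °C
Reagents that add atoms: none
Why: Acid-catalysed acetal exchange (MOM cleavage by methanolysis) under conditions mild enough that the monosubstituted alkene should not be protonated and the trans ketol, which has no acid-labile stereocentre, is kept.

Compound list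
1 | 2,4,6-trihydroxybenzaldehyde | O=Cc1c(O)cc(O)cc1O | starting material
2 | 2,6-dihydroxy-4-(methoxymethoxy)benzaldehyde | COCOc1cc(O)c(C=O)c(O)c1 | intermediate
3 | 1-bromo-3-methylbut-2-ene (prenyl bromide) | CC(C)=CCBr | starting material
4 | 2-hydroxy-4-(methoxymethoxy)-6-[(3-methylbut-2-en-1-yl)oxy]benzaldehyde | COCOc1cc(O)c(C=O)c(OCC=C(C)C)c1 | intermediate
5 | methyl 2-hydroxy-2-(4-hydroxyphenyl)acetate (methyl 4-hydroxymandelate, racemic) | COC(=O)C(O)c1ccc(O)cc1 | starting material
6 | methyl 2-hydroxy-2-[4-(methoxymethoxy)phenyl]acetate (racemic) | COCOc1ccc(cc1)C(O)C(=O)OC | intermediate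
7 | methyl 2-{2-formyl-5-(methoxymethoxy)-3-[(3-methylbut-2-en-1-yl)oxy]phenoxy}-2-[4-(methoxymethoxy)phenyl]acetate (racemic) | COC(=O)C(Oc1cc(OCOC)cc(OCC=C(C)C)c1C=O)c1ccc(OCOC)cc1 | intermediate
8 | 2-{2-(hydroxymethyl)-5-(methoxymethoxy)-3-[(3-methylbut-2-en-1-yl)oxy]phenoxy}-2-[4-(methoxymethoxy)phenyl]ethan-1-ol (racemic) | OCC(Oc1cc(OCOC)cc(OCC=C(C)C)c1CO)c1ccc(OCOC)cc1 | intermediate
9 | 2-{2-hydroxy-1-[4-(methoxymethoxy)phenyl]ethoxy}-4-(methoxymethoxy)-6-[(3-methylbut-2-en-1-yl)oxy]benzaldehyde (racemic; not isolated) | OCC(Oc1cc(OCOC)cc(OCC=C(C)C)c1C=O)c1ccc(OCOC)cc1 | intermediate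
10 | 2-{2-formyl-5-(methoxymethoxy)-3-[(3-methylbut-2-en-1-yl)oxy]phenoxy}-2-[4-(methoxymethoxy)phenyl]acetaldehyde (racemic) | O=CC(Oc1cc(OCOC)cc(OCC=C(C)C)c1C=O)c1ccc(OCOC)cc1 | intermediate
11 | (2R,3R)-3-hydroxy-7-(methoxymethoxy)-2-[4-(methoxymethoxy)phenyl]-5-[(3-methylbut-2-en-1-yl)oxy]chroman-4-one | CC(C)=CCOc1cc(OCOC)cc2c1C(=O)[C@H](O)[C@@H](c1ccc(OCOC)cc1)O2 | intermediate
12 | (2R,3R)-3-hydroxy-7-(methoxymethoxy)-2-[4-(methoxymethoxy)phenyl]-6-(2-methylbut-3-en-2-yl)-2,3-dihydro-4H-chromene-4,5(6H)-dione (both C6 epimers; not isolated) | C=CC(C)(C)C1C(=O)C2=C(C=C1OCOC)O[C@H](c1ccc(OCOC)cc1)[C@@H](O)C2=O | intermediate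
13 | (2R,3R)-3,5-dihydroxy-7-(methoxymethoxy)-2-[4-(methoxymethoxy)phenyl]-6-(2-methylbut-3-en-2-yl)chroman-4-one | C=CC(C)(C)c1c(OCOC)cc2c(c1O)C(=O)[C@H](O)[C@@H](c1ccc(OCOC)cc1)O2 | intermediate
14 | (2R,3R)-3,5,7-trihydroxy-2-(4-hydroxyphenyl)-6-(2-methylbut-3-en-2-yl)chroman-4-one (CNP0527000.1) | C=CC(C)(C)c1c(O)cc2c(c1O)C(=O)[C@H](O)[C@@H](c1ccc(O)cc1)O2 | target

Total step count: 9. Longest linear sequence: 8 steps (steps 1, 2, 4, 5, 6, 7, 8, 9).

Steps most likely to fail

Step 7 (proposed new method). The carbene may add to the aliphatic aldehyde and the resulting acyl anion equivalent may expel the O1 aryloxide (internal redox to an ester). Acyl anion formation at the hindered, electron-rich ring A aldehyde may be too slow to turn over. Racemisation of the acceptor may lag behind cyclisation, which would lower the enantiomeric purity. The fallback uses known chemistry only, sets out from 4 and returns at 11. Methylmagnesium bromide (CH3MgBr, excess) adds to the formyl group of 4 to give 2-(1-hydroxyethyl)-5-(methoxymethoxy)-3-[(3-methylbut-2-en-1-yl)oxy]phenol F1. MnO2 oxidises the benzylic carbinol to 1-{2-hydroxy-4-(methoxymethoxy)-6-[(3-methylbut-2-en-1-yl)oxy]phenyl}ethan-1-one F2. N,N-Dimethylformamide dimethyl acetal converts this into (E)-3-(dimethylamino)-1-{2-hydroxy-4-(methoxymethoxy)-6-[(3-methylbut-2-en-1-yl)oxy]phenyl}prop-2-en-1-one F3, which closes in warm acetic acid to 7-(methoxymethoxy)-5-[(3-methylbut-2-en-1-yl)oxy]-4H-chromen-4-one F4. Asymmetric conjugate addition of 4-(methoxymethoxy)phenylboronic acid (Pd(OCOCF3)2 with the tert-butyl pyridine-oxazoline ligand enantiomer that leads to the 2S series, NH4PF6, moist 1,2-dichloroethane, 60 °C) gives (2S)-7-(methoxymethoxy)-2-[4-(methoxymethoxy)phenyl]-5-[(3-methylbut-2-en-1-yl)oxy]chroman-4-one F5. Its potassium enolate (KN(SiMe3)2, THF, −78 °C) is hydroxylated with 3-phenyl-2-(phenylsulfonyl)oxaziridine on the face opposite to the C2 aryl group, which gives the trans ketol 11 and leaves the prenyl alkene untouched.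

Step 8. Dienone 12 may undergo a second [3,3] shift across C7 to C8 faster than it aromatises, so that the allyl unit drifts to C8 as a normal prenyl group; the free ketol may also tie up the europium catalyst. The fallback replaces the sigmatropic shift by a directed halogenation and a cross-coupling, sets out from 11 and returns at 13. Pd(PPh3)4 and morpholine in THF remove the prenyl group and give (2R,3R)-3,5-dihydroxy-7-(methoxymethoxy)-2-[4-(methoxymethoxy)phenyl]chroman-4-one F6. Benzyltrimethylammonium dichloroiodate with CaCO3 in CH2Cl2–MeOH should iodinate ortho to the chelated 5-hydroxyl and give (2R,3R)-3,5-dihydroxy-6-iodo-7-(methoxymethoxy)-2-[4-(methoxymethoxy)phenyl]chroman-4-one F7. A Suzuki–Miyaura coupling with 4,4,5,5-tetramethyl-2-(3-methylbut-2-en-1-yl)-1,3,2-dioxaborolane then joins the gamma (tertiary) carbon of the allylboronate to C6 to give 13; the conditions are Pd(OAc)2, a bulky biaryl dialkylphosphine ligand chosen for gamma-selectivity, K3PO4 and aqueous THF.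

Step 6. The mono-oxidised stage may close to a seven-membered lactol and be oxidised further to a lactone, and the enolisable dialdehyde may hydrate, aldolise or air-oxidise during handling. The fallback splits the oxidation into two chemoselective operations, sets out from 8 and returns at 10 (F0: no compound outside the list is made). MnO2 in CH2Cl2 oxidises only the benzylic alcohol, so that hydroxy aldehyde 9 is isolated and purified. The remaining primary alcohol is then oxidised by the Parikh–Doering method (SO3·pyridine, DMSO, i-Pr2NEt, CH2Cl2, 0 °C). After a cold aqueous wash the solution of 10 goes straight into step 7.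

Further compounds
F1 | step 7 | 2-(1-hydroxyethyl)-5-(methoxymethoxy)-3-[(3-methylbut-2-en-1-yl)oxy]phenol (racemic) | CC(O)c1c(O)cc(OCOC)cc1OCC=C(C)C
F2 | step 7 | 1-{2-hydroxy-4-(methoxymethoxy)-6-[(3-methylbut-2-en-1-yl)oxy]phenyl}ethan-1-one | CC(=O)c1c(O)cc(OCOC)cc1OCC=C(C)C
F3 | step 7 | (E)-3-(dimethylamino)-1-{2-hydroxy-4-(methoxymethoxy)-6-[(3-methylbut-2-en-1-yl)oxy]phenyl}prop-2-en-1-one | CN(C)/C=C/C(=O)c1c(O)cc(OCOC)cc1OCC=C(C)C
F4 | step 7 | 7-(methoxymethoxy)-5-[(3-methylbut-2-en-1-yl)oxy]-4H-chromen-4-one | CC(C)=CCOc1cc(OCOC)cc2occc(=O)c12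
F5 | step 7 | (2S)-7-(methoxymethoxy)-2-[4-(methoxymethoxy)phenyl]-5-[(3-methylbut-2-en-1-yl)oxy]chroman-4-one | CC(C)=CCOc1cc(OCOC)cc2c1C(=O)C[C@@H](c1ccc(OCOC)cc1)O2
F6 | step 8 | (2R,3R)-3,5-dihydroxy-7-(methoxymethoxy)-2-[4-(methoxymethoxy)phenyl]chroman-4-one | Oc1cc(OCOC)cc2c1C(=O)[C@H](O)[C@@H](c1ccc(OCOC)cc1)O2
F7 | step 8 | (2R,3R)-3,5-dihydroxy-6-iodo-7-(methoxymethoxy)-2-[4-(methoxymethoxy)phenyl]chroman-4-one | Oc1c(I)c(OCOC)cc2c1C(=O)[C@H](O)[C@@H](c1ccc(OCOC)cc1)O2
F0 | step 6 | none | none
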